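**Plan**
- Retrosynthesis: the two ring A acetates are put back on the 5- and 7-hydroxyls, then ring C is opened at O1–C2 to an open-chain ortho-hydroxyaryl ketone whose C2 is an unfunctionalised benzylic CH2. The C3–O ester bond and the C4–C4a aryl ketone bond are cut next.
- Enabling feature: Ph–C2–C3(O)–C4(=O) of ring C is the carbon skeleton of 3-phenyllactic acid, and ring A is phloroglucinol. The acylphloroglucinol therefore lacks only the O1–C2 bond, and C2 is a benzylic methylene held next to a ring A phenol.
- Forward: the chain is joined at C4–C4a (aryllithium on a Weinreb amide), the C3 ester is installed, ring A is differentiated into two acetates and one chelated free hydroxyl, ring C closes last by benzylic C–H etherification, and the acetates are removed.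
- Stereochemistry: C3 comes from D-phenylalanine (diazotisation with retention), the side-chain centre from (S)-2-methylbutanoic acid, and C2 is set in the ring closure, trans to C3.

Key step: step 10

Assumption: the configuration at C2 in step 10 is taken to be governed by C3. The bisoxazoline antipode written there is assumed to be the matched one and would be exchanged for its mirror image if it were not.

**Step 1**
Reactants: 1 D-phenylalanine
Product: 4 (R)-2-hydroxy-3-phenylpropanoic acid (D-phenyllactic acid), via (R)-diazonium carboxylate 2 (not isolated), via (S)-α-lactone 3 (not isolated)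
Conditions: NaNO2, 1 M aq. H2SO4, 0 °C → rt
Reagents that add atoms: water, O
Why: Deaminative hydroxylation of an α-amino acid by diazotisation runs with overall retention, because the carboxylate expels dinitrogen from 2 to give α-lactone 3 and water reopens it, each with inversion, so the future C3 is fixed as R.

**Step 2**
Reactants: 4 (R)-2-hydroxy-3-phenylpropanoic acid
Product: 5 (R)-2-hydroxy-N-methoxy-N-methyl-3-phenylpropanamide
Conditions: MeNHOMe·HCl, EDC·HCl, HOBt, N-methylmorpholine, CH2Cl2, 0 °C → rt
Reagents that add atoms: N,O-dimethylhydroxylamine hydrochloride, CNOC.Cl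
Why: Carbodiimide/HOBt amide coupling favours the amine over the secondary hydroxyl, so the Weinreb amide should form without hydroxyl protection and without touching the stereocentre.

**Step 3**
Reactants: 5 (R)-2-hydroxy-N-methoxy-N-methyl-3-phenylpropanamide
Product: 6 (R)-2-(tert-butyldimethylsilyloxy)-N-methoxy-N-methyl-3-phenylpropanamide
Conditions: TBSCl, imidazole, DMF, rt
Reagents that add atoms: tert-butyldimethylsilyl chloride, CC(C)(C)[Si](C)(C)Cl
Why: Imidazole-mediated silylation of the secondary alcohol masks the hydroxyl against the aryllithium of step 5.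

**Step 4**
Reactants: 7 phloroglucinol
Product: 8 1,3,5-tris(methoxymethoxy)benzene
Conditions: MOMCl, i-Pr2NEt, CH2Cl2 (a little DMF), 0 °C → rt
Reagents that add atoms: chloromethyl methyl ether, COCCl
Why: Williamson-type O-alkylation of the three phenols with the hard electrophile MOMCl gives the triether whose acetal oxygens later direct ortho-lithiation.

**Step 5**
Reactants: 8 1,3,5-tris(methoxymethoxy)benzene; 6 (R)-2-(tert-butyldimethylsilyloxy)-N-methoxy-N-methyl-3-phenylpropanamide
Product: 11 (R)-2-(tert-butyldimethylsilyloxy)-3-phenyl-1-[2,4,6-tris(methoxymethoxy)phenyl]propan-1-one, via 2,4,6-tris(methoxymethoxy)phenyllithium 9 (not isolated), via lithium hemiaminal adduct 10 (not isolated)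
Conditions: 8, n-BuLi, THF, 0 °C; then 6, −78 → 0 °C; aq. NH4Cl
Reagents that add atoms: none
Why: Directed ortho-metalation between two methoxymethoxy groups gives aryllithium 9, which adds once to the Weinreb amide because chelated adduct 10 survives until the quench (Weinreb ketone synthesis), forming C4–C4a without enolising the α-silyloxy centre.

**Step 6**
Reactants: 11 (R)-2-(tert-butyldimethylsilyloxy)-3-phenyl-1-[2,4,6-tris(methoxymethoxy)phenyl]propan-1-one
Product: 12 (R)-2-hydroxy-3-phenyl-1-[2,4,6-tris(methoxymethoxy)phenyl]propan-1-one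
Conditions: HF·pyridine, pyridine, THF, 0 °C → rt
Reagents that add atoms: none
Why: Fluoride-mediated desilylation under buffered, non-basic conditions frees the secondary alcohol while the aryl acetals stay on and the α-ketol centre is not exposed to base.

**Step 7**
Reactants: 12 (R)-2-hydroxy-3-phenyl-1-[2,4,6-tris(methoxymethoxy)phenyl]propan-1-one; 13 (S)-2-methylbutanoic acid
Product: 14 (R)-1-oxo-3-phenyl-1-[2,4,6-tris(methoxymethoxy)phenyl]propan-2-yl (S)-2-methylbutanoate
Conditions: DCC, DMAP (cat.), CH2Cl2, 0 °C → rt
Reagents that add atoms: none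
Why: Steglich esterification acylates the only free hydroxyl, and the mild temperature and catalytic DMAP should leave both the α-branched acid centre and the α-ketol centre intact.

**Step 8**
Reactants: 14 (R)-1-oxo-3-phenyl-1-[2,4,6-tris(methoxymethoxy)phenyl]propan-2-yl (S)-2-methylbutanoate
Product: 15 (R)-1-oxo-3-phenyl-1-(2,4,6-trihydroxyphenyl)propan-2-yl (S)-2-methylbutanoate
Conditions: HCl (ca. 0.5 M) in MeOH/THF, 35 °C
Reagents that add atoms: none
Why: Acid-catalysed acetal exchange removes the three phenolic methoxymethyl groups as dimethoxymethane, which also keeps formaldehyde away from the nucleophilic ring A, while the hindered secondary ester is transesterified far more slowly.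

**Step 9**
Reactants: 15 (R)-1-oxo-3-phenyl-1-(2,4,6-trihydroxyphenyl)propan-2-yl (S)-2-methylbutanoate
Product: 16 (R)-1-(2,4-diacetoxy-6-hydroxyphenyl)-1-oxo-3-phenylpropan-2-yl (S)-2-methylbutanoate
Conditions: Ac2O (2.1 equiv), pyridine, CH2Cl2, −10 → 0 °C
Reagents that add atoms: acetic anhydride, CC(=O)OC(C)=O
Why: Pyridine-mediated acetylation takes the para phenol and one ortho phenol, after which the remaining ortho hydroxyl is locked in a hydrogen bond to the ketone and is left free, as the 5-hydroxyl of flavonoids is under limited acylation.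

**Step 10**
Reactants: 16 (R)-1-(2,4-diacetoxy-6-hydroxyphenyl)-1-oxo-3-phenylpropan-2-yl (S)-2-methylbutanoate
Product: 17 (2R,3R)-5,7-diacetoxy-4-oxo-2-phenylchroman-3-yl (S)-2-methylbutanoate
Conditions: NFSI (1.4 equiv), [Cu(MeCN)4]PF6 (10 mol%), 2,2'-(propane-2,2-diyl)bis[(4S)-4-phenyl-4,5-dihydrooxazole] (12 mol%), (MeO)2P(O)H (0.3 equiv), CH2Cl2/HFIP 4:1, 35 °C
Reagents that add atoms: none
Why: Proposed new method: monovalent copper reduces NFSI to a divalent copper fluoride and the bis(phenylsulfonyl)imidyl radical, which removes a hydrogen atom from the benzylic C2 methylene; the benzylic radical is captured by divalent copper bearing the neighbouring phenoxide and C–O reductive elimination from trivalent copper forms O1–C2, while oxidation to the benzylic cation (or a transient benzylic fluoride re-ionised in HFIP) followed by capture by the phenol leads to the same bond. The closest known reactions are the copper/NFSI radical-relay benzylic C–H etherification with alcohols and the enantioselective copper–bisoxazoline benzylic C–H cyanation; new here is the intramolecular use of a phenol next to an existing stereocentre. Ring C closes in a 6-exo-tet sense, the phenol oxygen being held beside C2 by its hydrogen bond to the C4 ketone. The new C2 centre is controlled by C3: in the chair-like closure phenyl and the C3 acyloxy group both sit equatorial, which gives the 2,3-trans (2R,3R) isomer, also the more stable one, and the chiral ligand is meant to reinforce this. The step needs site selectivity for C2–H over C3–H, the ester α-C–H and the C2–H of the product, and it needs ring A to escape oxidation, fluorination and sulfonimidation. Polarity matching of the electrophilic nitrogen radical with the most hydridic C–H, the deactivation of ring A by its acyl and two acetoxy groups, the vinylogous-ester character of O1 in 17 and the limited charge of NFSI are expected to secure this.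

**Step 11**
Reactants: 17 (2R,3R)-5,7-diacetoxy-4-oxo-2-phenylchroman-3-yl (S)-2-methylbutanoate
Product: 18 (2R,3R)-5,7-dihydroxy-4-oxo-2-phenylchroman-3-yl (S)-2-methylbutanoate (target)
Conditions: NH4OAc, MeOH/H2O 4:1, rt
Reagents that add atoms: none
Why: Ammonium acetate-buffered transesterification cleaves aryl acetates, whose phenoxide leaving groups are far better than the secondary alkoxide of the C3 ester, in a medium too weakly basic to enolise C3 or open ring C.

**Compound list**
1 | D-phenylalanine | N[C@H](Cc1ccccc1)C(=O)O | starting material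
2 | (R)-2-diazonio-3-phenylpropanoate (diazonium carboxylate) | N#[N+][C@H](Cc1ccccc1)C(=O)[O-] | intermediate (not isolated)
3 | (S)-3-benzyloxiran-2-one (α-lactone) | O=C1O[C@H]1Cc2ccccc2 | intermediate (not isolated)
4 | (R)-2-hydroxy-3-phenylpropanoic acid | O[C@H](Cc1ccccc1)C(=O)O | intermediate
5 | (R)-2-hydroxy-N-methoxy-N-methyl-3-phenylpropanamide | O[C@H](Cc1ccccc1)C(=O)N(C)OC | intermediate
6 | (R)-2-(tert-butyldimethylsilyloxy)-N-methoxy-N-methyl-3-phenylpropanamide | CC(C)(C)[Si](C)(C)O[C@H](Cc1ccccc1)C(=O)N(C)OC | intermediate
7 | phloroglucinol | Oc1cc(O)cc(O)c1 | starting material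
8 | 1,3,5-tris(methoxymethoxy)benzene | COCOc1cc(OCOC)cc(OCOC)c1 | intermediate
9 | 2,4,6-tris(methoxymethoxy)phenyllithium | [Li]c1c(OCOC)cc(OCOC)cc1OCOC | intermediate (not isolated)
10 | lithium hemiaminal adduct of 9 and 6 (hemiaminal carbon configuration undefined, (R) at the silyloxy carbon) | [Li]OC(N(C)OC)(c1c(OCOC)cc(OCOC)cc1OCOC)[C@@H](Cc1ccccc1)O[Si](C)(C)C(C)(C)C | intermediate (not isolated)
11 | (R)-2-(tert-butyldimethylsilyloxy)-3-phenyl-1-[2,4,6-tris(methoxymethoxy)phenyl]propan-1-one | CC(C)(C)[Si](C)(C)O[C@H](Cc1ccccc1)C(=O)c1c(OCOC)cc(OCOC)cc1OCOC | intermediate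
12 | (R)-2-hydroxy-3-phenyl-1-[2,4,6-tris(methoxymethoxy)phenyl]propan-1-one | O[C@H](Cc1ccccc1)C(=O)c1c(OCOC)cc(OCOC)cc1OCOC | intermediate
13 | (S)-2-methylbutanoic acid | CC[C@H](C)C(=O)O | starting material
14 | (R)-1-oxo-3-phenyl-1-[2,4,6-tris(methoxymethoxy)phenyl]propan-2-yl (S)-2-methylbutanoate | CC[C@H](C)C(=O)O[C@H](Cc1ccccc1)C(=O)c1c(OCOC)cc(OCOC)cc1OCOC | intermediate
15 | (R)-1-oxo-3-phenyl-1-(2,4,6-trihydroxyphenyl)propan-2-yl (S)-2-methylbutanoate | CC[C@H](C)C(=O)O[C@H](Cc1ccccc1)C(=O)c1c(O)cc(O)cc1O | intermediate
16 | (R)-1-(2,4-diacetoxy-6-hydroxyphenyl)-1-oxo-3-phenylpropan-2-yl (S)-2-methylbutanoate | CC[C@H](C)C(=O)O[C@H](Cc1ccccc1)C(=O)c1c(O)cc(OC(C)=O)cc1OC(C)=O | intermediate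
17 | (2R,3R)-5,7-diacetoxy-4-oxo-2-phenylchroman-3-yl (S)-2-methylbutanoate | CC[C@H](C)C(=O)O[C@H]1C(=O)c2c(OC(C)=O)cc(OC(C)=O)cc2O[C@@H]1c1ccccc1 | intermediate
18 | (2R,3R)-5,7-dihydroxy-4-oxo-2-phenylchroman-3-yl (S)-2-methylbutanoate | CC[C@H](C)C(=O)O[C@H]1C(=O)c2c(O)cc(O)cc2O[C@@H]1c1ccccc1 | target

**Step count**
Total: 11 steps. Longest linear sequence: 10 steps (steps 1, 2, 3, 5, 6, 7, 8, 9, 10, 11 from D-phenylalanine); step 4 is the only side-branch step.

**Steps most likely to fail**

Step 10 (Proposed new method). Hydrogen abstraction at the inductively deactivated benzylic methylene may be too slow to compete with oxidation or fluorination of the phenol-bearing ring, or the cyclised product may be oxidised further at C2. The fallback uses known chemistry and sets out from 15. Exhaustive acetylation (Ac2O, pyridine, cat. DMAP) would give the triacetate (R)-1-oxo-3-phenyl-1-(2,4,6-triacetoxyphenyl)propan-2-yl (S)-2-methylbutanoate F1, in which no phenol is left to react with a brominating agent. Wohl–Ziegler bromination (NBS, cat. AIBN, PhCF3, 80 °C) should then give the benzylic bromide (2S)-3-bromo-1-oxo-3-phenyl-1-(2,4,6-triacetoxyphenyl)propan-2-yl (S)-2-methylbutanoate F2 as both epimers at the brominated carbon (the ester-bearing centre keeps its geometry; only its descriptor changes). Treatment with NH4OAc in aqueous MeOH would free the phenols, and an ortho phenol would displace the bromide in an intramolecular Williamson closure. The 2,3-trans isomer is expected to be favoured through the chair with both substituents equatorial, and any cis isomer would be removed by chromatography. The route is rejoined at 18.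

Step 9. The acetylation may not stop cleanly at two acyl groups, so that the chelated hydroxyl is partly acetylated or one phenol is left unreacted. The fallback sets out from 15 and protects the chelated position before acylation. BF3·OEt2 in CH2Cl2 should give the difluoroboron chelate of 15 F3, in which boron bridges the ketone oxygen and one ortho phenolate oxygen. Acetylation with excess Ac2O and i-Pr2NEt would give the 4,6-di-O-acetyl difluoroboron chelate F4. Warming in MeOH should release the boron and return the route to 16.

Step 11. The solvolysis may not discriminate fully between the aryl acetates and the C3 alkyl ester, so that the 2-methylbutanoyl group is partly lost. The fallback sets out from 17 and accepts complete deacylation. K2CO3 in MeOH at 0 °C would give (2R,3R)-3,5,7-trihydroxy-2-phenylchroman-4-one (pinobanksin) F5. TBSCl (1 equiv) and imidazole should silylate the most acidic, non-chelated phenol to give (2R,3R)-7-(tert-butyldimethylsilyloxy)-3,5-dihydroxy-2-phenylchroman-4-one F6. Steglich esterification with 13 (DCC, cat. DMAP), to which the chelated 5-hydroxyl is inert, would give (2R,3R)-7-(tert-butyldimethylsilyloxy)-5-hydroxy-4-oxo-2-phenylchroman-3-yl (S)-2-methylbutanoate F7. HF·pyridine would then remove the silyl group and return the route to 18.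

**Further compounds**
F1 | step 10 | (R)-1-oxo-3-phenyl-1-(2,4,6-triacetoxyphenyl)propan-2-yl (S)-2-methylbutanoate | CC[C@H](C)C(=O)O[C@H](Cc1ccccc1)C(=O)c1c(OC(C)=O)cc(OC(C)=O)cc1OC(C)=O
F2 | step 10 | (2S)-3-bromo-1-oxo-3-phenyl-1-(2,4,6-triacetoxyphenyl)propan-2-yl (S)-2-methylbutanoate, both epimers at the brominated carbon | CC[C@H](C)C(=O)O[C@H](C(Br)c1ccccc1)C(=O)c1c(OC(C)=O)cc(OC(C)=O)cc1OC(C)=O
F3 | step 9 | difluoroboron chelate of 15 (boron on the ketone oxygen and one ortho phenolate oxygen) | CC[C@H](C)C(=O)O[C@H](Cc1ccccc1)C2=[O+][B-](F)(F)Oc3cc(O)cc(O)c23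
F4 | step 9 | 4,6-di-O-acetyl difluoroboron chelate | CC[C@H](C)C(=O)O[C@H](Cc1ccccc1)C2=[O+][B-](F)(F)Oc3cc(OC(C)=O)cc(OC(C)=O)c23
F5 | step 11 | (2R,3R)-3,5,7-trihydroxy-2-phenylchroman-4-one | O[C@H]1C(=O)c2c(O)cc(O)cc2O[C@@H]1c1ccccc1
F6 | step 11 | (2R,3R)-7-(tert-butyldimethylsilyloxy)-3,5-dihydroxy-2-phenylchroman-4-one | O[C@H]1C(=O)c2c(O)cc(O[Si](C)(C)C(C)(C)C)cc2O[C@@H]1c1ccccc1
F7 | step 11 | (2R,3R)-7-(tert-butyldimethylsilyloxy)-5-hydroxy-4-oxo-2-phenylchroman-3-yl (S)-2-methylbutanoate | CC[C@H](C)C(=O)O[C@H]1C(=O)c2c(O)cc(O[Si](C)(C)C(C)(C)C)cc2O[C@@H]1c1ccccc1
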